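**Retrosynthetic overview**

1. Ester C–O: target ⇒ 1,4-epoxyeudesman-6-ol + 4-methoxybenzoyl chloride.
2. C5–H and C6–OH ⇒ syn hydroboration–oxidation of 1,4-epoxyeudesm-5-ene from the face of the oxygen bridge; this sets the trans ring fusion and puts 6-OH cis to the isopropyl group.
3. Key disconnection, C4–O and C4–C5 together ⇒ a monocyclic silyl ether/ketal/vinylsilane: one acid-triggered operation closes the oxolane (as an oxocarbenium ion) and then ring A by vinylsilane attack, giving the whole 7-oxabicyclo[2.2.1]heptane.
4. Vinylsilane ⇒ ketone (Shapiro reaction); C10–C1 ⇒ reductive aldol of (R)-carvotanacetone with a ketal aldehyde, which sets C10 and C1 from C7.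
5. Ring order: ring B from (R)-carvone (chiral pool, carries C7) → oxolane and ring A together → C5/C6 functionalisation → ester.

Atom labels C1–C15 are the eudesmane positions of the target (C14 = methyl on C10, C15 = methyl on C4; exo = the face of the oxygen bridge).

Assumption: 3-(2-methyl-1,3-dioxolan-2-yl)propanal is bought as a catalogue building block.

**Route**

Step 1
Reactants: 1 (R)-(−)-carvone
Product: 2 (R)-carvotanacetone, (5R)-2-methyl-5-(propan-2-yl)cyclohex-2-en-1-one
Conditions: H2 (1 atm), RhCl(PPh3)3 (1 mol %), toluene, rt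
Reagents that add atoms: none
Why: Homogeneous catalytic hydrogenation with RhCl(PPh3)3 reduces only the unhindered 1,1-disubstituted isopropenyl alkene and leaves the conjugated trisubstituted enone, so the (R) centre (later C7) is untouched.

Step 2
Reactants: 2 (R)-carvotanacetone; 3 3-(2-methyl-1,3-dioxolan-2-yl)propanal
Product: 5 (2R,5R)-2-[(1R)-1-hydroxy-3-(2-methyl-1,3-dioxolan-2-yl)propyl]-2-methyl-5-(propan-2-yl)cyclohexan-1-one, via lithium enolate 4 (not isolated)
Conditions: LiBH(s-Bu)3 (1.05 equiv), THF, −78 °C, 1 h; then 3 (1.2 equiv), −78 °C, 1 h; H2O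
Reagents that add atoms: none
Why: Conjugate reduction gives the regiodefined tetrasubstituted lithium enolate, and the aldol addition (Zimmerman–Traxler chair) takes the aldehyde axially onto the enolate face cis to the isopropyl group (the sense known from annulations of dihydrocarvone to the 10-epi series), setting C10, while the equatorial aldehyde chain sets C1 with OH anti to the ring CH2.

Step 3
Reactants: 5 aldol adduct
Product: 6 2,4,6-triisopropylbenzenesulfonylhydrazone of 5 (N–N bond anti to the quaternary carbon C10)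
Conditions: 2,4,6-(i-Pr)3C6H2SO2NHNH2 (1.2 equiv), PPTS (5 mol %), 4 Å MS, THF, rt → 40 °C
Reagents that add atoms: 2,4,6-triisopropylbenzenesulfonohydrazide, CC(C)c1cc(C(C)C)c(S(=O)(=O)NN)c(C(C)C)c1
Why: Hydrazone formation under nearly neutral conditions leaves the dioxolane and the β-hydroxy ketone intact and touches no stereocentre; the sulfonamide nitrogen sits syn to the only α-CH2 (C6).

Step 4
Reactants: 6 trisylhydrazone
Product: 8 vinylsilane silyl ether (C5–SiMe3 on the C5=C6 alkene, C1–OSiMe3, dioxolane intact; C1, C7, C10 as in 5), via vinyllithium alkoxide 7 (not isolated)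
Conditions: n-BuLi (3.3 equiv), TMEDA, THF, −78 → 0 °C; then Me3SiCl (4 equiv), −78 °C → rt
Reagents that add atoms: chlorotrimethylsilane, C[Si](C)(C)Cl
Why: Shapiro reaction: after N–H and O–H deprotonation the hydrazone is deprotonated at C6 (C10 has no hydrogen, so the regiochemistry is unambiguous), loses sulfinate and N2 to give the C5 vinyllithium, and Me3SiCl silylates both carbon and oxygen without touching a stereocentre.

Step 5
Reactants: 8 vinylsilane silyl ether
Product: 10 (1R,4S,7S,10S)-1,4-epoxyeudesm-5-ene, via oxocarbenium triflate 9 (not isolated)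
Conditions: Me3SiOTf (0.2 equiv), 2,6-di-tert-butyl-4-methylpyridine (0.3 equiv), CH2Cl2, −78 → −20 °C
Reagents that add atoms: none
Why: Proposed new method: Me3SiOTf opens the dioxolane, the C1 silyl ether oxygen closes onto the cation to give the five-membered oxocarbenium ion 9 (Noyori-type silyl ether/ketal exchange), and the vinylsilane carbon C5, two atoms away on C10, attacks C4 at the silicon-bearing carbon (β-silyl cation, loss of Me3Si+ regenerates the catalyst), so the oxolane and ring A form in one operation with C4 fixed by the bridge and the C5=C6 alkene kept; the closest known chemistry is the Overman vinylsilane-terminated oxocarbenium (Prins) cyclisation, and the geometry matches the π-route to norbornyl systems.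

Step 6
Reactants: 10 1,4-epoxyeudesm-5-ene
Product: 12 (1R,4S,5R,6R,7S,10S)-1,4-epoxyeudesman-6-ol, via alkylborane 11 (not isolated)
Conditions: BH3·SMe2 (1.5 equiv), CH2Cl2, 0 °C → rt; then NaOH (3 M aq.), H2O2 (30 %), THF, 0 °C → rt
Reagents that add atoms: hydrogen peroxide, OO
Why: Hydroboration–oxidation: boron adds to the less substituted C6 and hydrogen to C5 in a syn fashion from the exo face, because the endo face is closed by the 10-methyl group and the C2–C3 bridge and the basic bridge oxygen can pre-complex the borane, and oxidation with retention gives 5-H and 6-OH both exo, i.e. the trans ring fusion with 6-OH cis to the isopropyl group.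

Step 7
Reactants: 12 1,4-epoxyeudesman-6-ol; 13 4-methoxybenzoyl chloride
Product: 14 (1R,4S,5R,6R,7S,10S)-1,4-epoxyeudesman-6-yl 4-methoxybenzoate (CNP0196044.2)
Conditions: 13 (1.5 equiv), Et3N (3 equiv), DMAP (0.2 equiv), CH2Cl2, 0 °C → rt
Reagents that add atoms: none
Why: DMAP-catalysed acylation (acylpyridinium transfer) of the secondary alcohol forms the ester without touching any stereocentre.

**Compound list**

1 | (R)-(−)-carvone, (5R)-2-methyl-5-(prop-1-en-2-yl)cyclohex-2-en-1-one | CC1=CC[C@H](CC1=O)C(C)=C | starting material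
2 | (R)-carvotanacetone, (5R)-2-methyl-5-(propan-2-yl)cyclohex-2-en-1-one | CC1=CC[C@H](CC1=O)C(C)C | intermediate
3 | 3-(2-methyl-1,3-dioxolan-2-yl)propanal | CC1(CCC=O)OCCO1 | starting material
4 | lithium (5R)-2-methyl-5-(propan-2-yl)cyclohex-1-en-1-olate (not isolated) | CC1=C([O-])C[C@@H](CC1)C(C)C.[Li+] | intermediate
5 | (2R,5R)-2-[(1R)-1-hydroxy-3-(2-methyl-1,3-dioxolan-2-yl)propyl]-2-methyl-5-(propan-2-yl)cyclohexan-1-one | O=C1C[C@H](C(C)C)CC[C@]1(C)[C@H](O)CCC2(C)OCCO2 | intermediate
6 | 2,4,6-triisopropylbenzenesulfonylhydrazone of 5 | CC(C)c1cc(C(C)C)c(c(C(C)C)c1)S(=O)(=O)N/N=C2\C[C@H](C(C)C)CC[C@]2(C)[C@H](O)CCC3(C)OCCO3 | intermediate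
7 | C5 vinyllithium with lithium alkoxide at C1 (not isolated) | [Li]C1=C[C@H](C(C)C)CC[C@]1(C)[C@H](O[Li])CCC2(C)OCCO2 | intermediate
8 | C5-trimethylsilyl C5=C6 alkene with C1 trimethylsilyl ether and dioxolane | C[Si](C)(C)C1=C[C@H](C(C)C)CC[C@]1(C)[C@H](O[Si](C)(C)C)CCC2(C)OCCO2 | intermediate
9 | five-membered 2-methyl oxocarbenium ion carrying the silylcyclohexenyl group, triflate salt (not isolated) | CC1=[O+][C@H](CC1)[C@@]2(C)CC[C@@H](C(C)C)C=C2[Si](C)(C)C.[O-]S(=O)(=O)C(F)(F)F | intermediate
10 | (1R,4S,7S,10S)-1,4-epoxyeudesm-5-ene | C1=C2[C@]3(C)CC[C@@H](O3)[C@@]2(C)CC[C@H]1C(C)C | intermediate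
11 | (1,4-epoxyeudesman-6-yl)borane, boron and 5-H on the exo face (not isolated) | B[C@@H]1[C@H](C(C)C)CC[C@]2(C)[C@H]3CC[C@](C)(O3)[C@@H]12 | intermediate
12 | (1R,4S,5R,6R,7S,10S)-1,4-epoxyeudesman-6-ol | O[C@@H]1[C@H](C(C)C)CC[C@]2(C)[C@H]3CC[C@](C)(O3)[C@@H]12 | intermediate
13 | 4-methoxybenzoyl chloride | COc1ccc(cc1)C(Cl)=O | starting material
14 | (1R,4S,5R,6R,7S,10S)-1,4-epoxyeudesman-6-yl 4-methoxybenzoate | COc1ccc(C(=O)O[C@@H]2[C@H](C(C)C)CC[C@]3(C)[C@H]4CC[C@](C)(O4)[C@@H]23)cc1 | target

**Step count and risks**

Total steps: 7. Longest linear sequence: 7 (1 → 14).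

Most likely to fail, first: step 5. The oxocarbenium ion could be attacked through C6 instead of C5, which would give an 8-oxabicyclo[3.2.1]octane; the vinylsilane could also be protodesilylated, and the 7-oxabicyclo[2.2.1]heptane is strained. The fallback sets out from 8 and comes back at 10, and it replaces the cationic closure by a carbopalladation whose regiochemistry is fixed by ring size. N-iodosuccinimide (MeCN, 0 °C) followed by PPTS in hot toluene exchanges silicon for iodine and turns the silyl ether/ketal into the cyclic enol ether, giving the vinyl iodide dihydrofuran F1. An intramolecular Heck reaction (Pd(OAc)2, PPh3, Ag2CO3, MeCN, 80 °C) adds C5 to the oxygen-bearing alkene carbon C4 in the 5-exo mode and, after syn β-hydride elimination, gives the diene F2. Diimide (KO2CN=NCO2K, AcOH, MeOH) then reduces only the strained disubstituted C2=C3 bond to give 10.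

Second: step 6. The isopropyl group on C7 lies on the exo side next to C6, so the borane may come from the endo face instead and give the cis-fused 5,6-bis-epimer.

Third: step 2. Two stereocentres are set at once; the facial selectivity (C10) and the chair selectivity (C1) may each be only moderate, and the aldolate can revert. The fallback sets out from 2 and comes back at 5. Conjugate reduction with LiBH(s-Bu)3 and trapping with Me3SiCl/Et3N gives the isolable silyl enol ether F3. A Mukaiyama aldol addition to 3 (BF3·OEt2, CH2Cl2, −78 °C) through an open transition state then gives 5 irreversibly, and the diastereomers are separated by chromatography.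

**Further compounds**

F1 | step 5 | vinyl iodide dihydrofuran: 2-[2-iodo-1-methyl-4-(propan-2-yl)cyclohex-2-en-1-yl]-5-methyl-2,3-dihydrofuran, configuration as in 8 | IC1=C[C@H](C(C)C)CC[C@]1(C)[C@H]2CC=C(C)O2
F2 | step 5 | (1R,4S,7S,10S)-1,4-epoxyeudesma-2,5-diene | C1=C2[C@]3(C)C=C[C@@H](O3)[C@@]2(C)CC[C@H]1C(C)C
F3 | step 2 | trimethyl{[(5R)-2-methyl-5-(propan-2-yl)cyclohex-1-en-1-yl]oxy}silane | CC1=C(O[Si](C)(C)C)C[C@@H](CC1)C(C)C
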